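All runs are calculated for substances that don't exist.

- The stirred, isothermal flask held substrate while reagent ran in steadily for 2.0 min. In north-east, at 10.0 s, the feed had delivered 8.33% of its dose, yet substrate had lost 42.0% of the charge, more than that.

| flask | substrate | reagent | remark | time |
|---|---|---|---|---|
| north-east | 0.050 M | 1 equiv (fed, over 2.0 min) | run made earlier; the fed solution adds 0.20 times the starting volume |  |
| north-west | 0.050 M | 4.7 equiv (fed, over 2.0 min) | run made earlier; the fed solution adds 0.20 times the starting volume |  |
| blue | 0.050 M | 0.800 equiv (fed, over 2.0 min) | the fed solution adds 0.20 times the starting volume | 2.0 min |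
| amber | 0.050 M | 4.00 equiv (fed, over 2.0 min) | the fed solution adds 0.20 times the starting volume | 2.0 min |

| run | time / s | mono adduct / % | substrate / % |
|---|---|---|---|
| north-east | 10.0 | 1.1 | 58.0 |
| north-east | 15.0 | 1.9 | 48.1 |
| north-east | 30.0 | 5.3 | 30.8 |
| north-east | 50.0 | 7.7 | 18.0 |
| north-east | 60.0 | 10.5 | 15.1 |
| north-east | 80.0 | 10.2 | 9.4 |
| north-west | 15.0 | 10.1 | 41.7 |
| north-west | 30.0 | 18.1 | 19.0 |
| north-west | 40.0 | 20.7 | 10.7 |
| north-west | 60.0 | 21.3 | 3.6 |
| north-west | 80.0 | 18.8 | 0.4 |

(readings scatter by 0.5 percentage points)
- which of these holds the largest part of the substrate at the end of blue (other mono adduct / substrate / mono adduct / double product)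
- which of these holds the largest part of the substrate at the end of amber (other mono adduct / substrate / mono adduct / double product)
- final mono adduct in amber, as a percentage of the substrate charged
- amounts are per litre of the starting volume; all of the dose is in the solution fed
- the analysis behind the earlier runs scatters by 0.5 percentage points, standard deviation
- a reading or a percentage of mono adduct counts all its forms, free or not

- I read this early loss as second order in substrate. Its half-life from the full charge, my self-clock, is the time multiplied by the fraction left over the fraction lost: 13.8 s. It gave 31.5% left at 30.0 s, against the north-east reading of 30.8%.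
- Taken by itself to the end of amber, the clock reckoned 89.7% of the charge as spent.
- North-west mono adduct fell from 21.3% at 60.0 s to 18.8% at 80.0 s. I assumed that gain and loss both follow the reagent, so I kept that height and let the loss rate grow with time and dose. My estimate for the end of amber was then 14.1%.
- The weak link was the first self-loss, which left room for 10.3%, less than that mono adduct. I put the north-west substrate readings back into the square of the fraction, up to 30.0 s, and the self-loss became 62.7%.
- On my reckoning that left 37.3% for reagent in amber. Taking other mono adduct as small, I estimated 23.2% as double product, ahead of my mono adduct. For blue I chose mono adduct, as the north-east reading was 10.2% at 80.0 s, above the substrate reading of 9.4%.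
- The forecast gave other mono adduct for blue, other mono adduct for amber and 12% for the final mono adduct, holding that “most substrate must go to the other mono adduct”.
- The flasks gave mono adduct in blue, double product in amber, and 15.3% of mono adduct in amber.

    substrate + reagent ⇌ mono adduct (K = 33.0 M⁻¹, k = 1.50 M⁻¹ s⁻¹)
    substrate + reagent → other mono adduct (k = 0.0610 M⁻¹ s⁻¹)
    reagent + mono adduct → double product (k = 1.00 M⁻¹ s⁻¹)
    reagent + other mono adduct → double product (k = 0.200 M⁻¹ s⁻¹)
    2 substrate → self-condensation product (k = 0.690 M⁻¹ s⁻¹)
    crystals ⇌ mono adduct, rate k6*(cs6 - [mono adduct]) while solid is left; crystals form when [mono adduct] > cs6 (solubility = 0.910 mM, k = 0.0570 s⁻¹)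

- Substrate lost to itself was the largest single effect on amber's mono adduct: with the path to self-condensation product struck out, mono adduct rose from 15.3% to 51.3%. That path had done half of its amber turnover by 0.105 min, inside the self-clock of 13.8 s. For a neighbouring flask, amber with 0.013 M of substrate, I reckoned the clock at 53.1 s. Self-condensation product there stood at 44.7%, below amber's 59.1%, and mono adduct reached 20.2%.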